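**Retrosynthetic overview**
- The acid comes from the aryl bromide (Br–Li exchange, CO2) as the last step.
- The (1E,3E)-diene is cut at its central sp2–sp2 bond: Heck union of an (E)-iodoalkene carrying ring A with (R)-6-bromo-2-methyl-2-vinylchromane.
- Key step: the pyran C2–O bond and the quaternary stereocentre are made together by a cobalt-hydride hydrogen-atom-transfer (MHAT) radical–polar crossover cycloisomerisation of an achiral dienyl phenol.
- The dienyl phenol comes from 4-bromophenol (Mannich base, ortho-quinone methide) and isoprene. The iodoalkene comes from 2-methylcyclohexanone (double methylation, enol triflate, Negishi alkylation, carboalumination–iodination).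
- Ring order: the cyclohexene (ring A) and the benzene ring are bought, ring A being fully substituted first; the pyran ring is the only ring closed, in the key step.

Assumption: the target stereocentre reads as (R) from the SMILES.
Assumption: the bromobutyne of step 3 is bought in its C-silyl-protected form.
Assumption: the sense of induction in step 7 must be found by experiment; the catalyst enantiomer used is the one that gives the (R) product.

**Step 1**
Reactants: 1 2-methylcyclohexanone
Product: 5 2,2,6-trimethylcyclohexanone, via kinetic lithium enolate 2 (not isolated), via 2,6-dimethylcyclohexanone 3 (not isolated), via second lithium enolate 4 (not isolated)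
Conditions: LiN(iPr)2 (commercial, 1.05 equiv), THF, −78 °C; MeI (1.0 equiv), −78 → 0 °C; recool, LiN(iPr)2 (1.1 equiv), −78 → 0 °C; MeI (1.2 equiv), → 23 °C (one pot)
Reagents that add atoms: methyl iodide (CI)
Why: Iterative enolate alkylation: kinetic deprotonation puts the first methyl at C6, and the symmetrical 2,6-dimethyl ketone can then only give the 2,2,6-pattern; the racemic centre of 5 is erased in step 2.

**Step 2**
Reactants: 5 2,2,6-trimethylcyclohexanone
Product: 6 2,6,6-trimethylcyclohex-1-en-1-yl trifluoromethanesulfonate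
Conditions: Tf2O, 2,6-di-tert-butyl-4-methylpyridine, CH2Cl2, 0 → 23 °C
Reagents that add atoms: trifluoromethanesulfonic anhydride (O=S(=O)(OS(=O)(=O)C(F)(F)F)C(F)(F)F)
Why: Enol triflate formation; only one enol is possible, so the tetrasubstituted ring A double bond is fixed regiospecifically.

**Step 3**
Reactants: 6 2,6,6-trimethylcyclohex-1-en-1-yl trifluoromethanesulfonate; 7 (4-bromobut-1-yn-1-yl)trimethylsilane
Product: 10 2-(but-3-yn-1-yl)-1,3,3-trimethylcyclohex-1-ene, via silylbutynylzinc bromide 8 (not isolated), via silyl enyne 9 (not isolated)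
Conditions: 7, Zn dust, LiCl, THF, 50 °C; then 6, Pd(OAc)2 (3 mol %), SPhos (6 mol %), THF, 60 °C; then K2CO3, MeOH, 23 °C
Reagents that add atoms: none
Why: Negishi sp2–sp3 cross-coupling of the alkenyl triflate with the primary alkylzinc reagent, followed in the same pot by methanolysis of the C–Si bond, gives the terminal alkyne and leaves the ring alkene untouched.

**Step 4**
Reactants: 10 2-(but-3-yn-1-yl)-1,3,3-trimethylcyclohex-1-ene
Product: 12 2-[(3E)-4-iodo-3-methylbut-3-en-1-yl]-1,3,3-trimethylcyclohex-1-ene, via alkenylalane 11 (not isolated)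
Conditions: Me3Al (2 equiv), Cp2ZrCl2 (0.25 equiv), CH2Cl2, 0 → 23 °C; then I2, THF, −30 → 0 °C
Reagents that add atoms: trimethylaluminium (C[Al](C)C); iodine (II)
Why: Negishi zirconium-catalysed syn-carboalumination places the methyl on the internal alkyne carbon, and iodinolysis with retention gives the (E)-iodoalkene, which fixes the trisubstituted double-bond geometry of the target.

**Step 5**
Reactants: 13 4-bromophenol
Product: 14 4-bromo-2-[(dimethylamino)methyl]phenol
Conditions: aq. CH2O (37 %), aq. Me2NH (40 %), EtOH, 23 → 70 °C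
Reagents that add atoms: formaldehyde (C=O); dimethylamine (CNC)
Why: Phenolic Mannich reaction; the para position is blocked by bromine, so aminomethylation goes ortho to the hydroxyl.

**Step 6**
Reactants: 14 4-bromo-2-[(dimethylamino)methyl]phenol; 15 2-methylbuta-1,3-diene (isoprene)
Product: 20 4-bromo-2-(3-methylidenepent-4-en-1-yl)phenol, via ammonium iodide 16 (not isolated), via isoprenylpotassium 17 (not isolated), via isoprenylmagnesium bromide 18 (not isolated), via ortho-quinone methide 19 (not isolated)
Conditions: (a) 14, MeI, THF, 23 °C; (b) separately 15, lithium 2,2,6,6-tetramethylpiperidide, KOt-Bu, THF, −78 °C, then MgBr2·OEt2; (c) add b (2.3 equiv) to a, −78 → 23 °C; H2O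
Reagents that add atoms: none
Why: N-methylation turns the amine into a leaving group, the magnesium phenoxide expels NMe3 to give the ortho-quinone methide, and 1,4-addition of the symmetrical 2-vinylallyl Grignard reagent (from allylic metalation of isoprene) rearomatises the ring and installs the 2-substituted butadiene.

**Step 7 (key step)**
Reactants: 20 4-bromo-2-(3-methylidenepent-4-en-1-yl)phenol
Product: 21 (2R)-6-bromo-2-ethenyl-2-methyl-3,4-dihydro-2H-chromene
Conditions: (salen)Co [C36H52CoN2O2, divalent cobalt, trans-diamine backbone] (5 mol %, enantiomer as required for (R)-21), N-fluoro-2,4,6-trimethylpyridinium triflate (1.2 equiv), PhSiH3 (1.1 equiv, syringe pump), PhCF3, 0 °C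
Reagents that add atoms: none
Why: Proposed new method: hydrogen-atom transfer from the trivalent cobalt hydride to the CH2 terminus of the 1,1-disubstituted end gives the tertiary allyl radical, which is captured by cobalt at its primary terminus, oxidised to the tetravalent allylcobalt and displaced in a 6-exo SN2′ sense by the phenol inside the chiral salen pocket, so the C2–O bond and the (R) centre form together (the eight-membered alternative cannot compete); the closest known reaction type is the enantioselective cobalt–salen MHAT/radical–polar crossover hydroalkoxylation of alkenols, extended here to a diene and a fully substituted allylic carbon, with asymmetric palladium allylic etherification as the closed-shell analogue.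

**Step 8**
Reactants: 21 (2R)-6-bromo-2-ethenyl-2-methyl-3,4-dihydro-2H-chromene; 12 2-[(3E)-4-iodo-3-methylbut-3-en-1-yl]-1,3,3-trimethylcyclohex-1-ene
Product: 22 (2R)-6-bromo-2-methyl-2-[(1E,3E)-4-methyl-6-(2,6,6-trimethylcyclohex-1-en-1-yl)hexa-1,3-dien-1-yl]-3,4-dihydro-2H-chromene
Conditions: Pd(OAc)2 (5 mol %), n-Bu4NCl, K2CO3, DMF, 50 °C
Reagents that add atoms: none
Why: Mizoroki–Heck reaction under Jeffery conditions: the alkenylpalladium from 12 adds to the unhindered CH2 of the vinyl group and syn β-hydride elimination (the only β-hydrogens are on the new CH2) gives the (1E,3E)-diene with the iodide geometry retained; the aryl bromide is inert at this temperature and the quaternary centre is not touched.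

**Step 9**
Reactants: 22 (2R)-6-bromo-2-methyl-2-[(1E,3E)-4-methyl-6-(2,6,6-trimethylcyclohex-1-en-1-yl)hexa-1,3-dien-1-yl]-3,4-dihydro-2H-chromene
Product: 24 (2R)-2-methyl-2-[(1E,3E)-4-methyl-6-(2,6,6-trimethylcyclohex-1-en-1-yl)hexa-1,3-dien-1-yl]-3,4-dihydro-2H-chromene-6-carboxylic acid, via aryllithium 23 (not isolated)
Conditions: n-BuLi (1.1 equiv), THF, −78 °C; CO2 (g), −78 → 0 °C; cold 0.5 M HCl to pH 3
Reagents that add atoms: carbon dioxide (O=C=O)
Why: Bromine–lithium exchange at −78 °C is faster than any addition to the diene, and carboxylation of the aryllithium followed by brief cold acidification gives the acid without ionising the tertiary allylic ether.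

**Compound list**
1 | 2-methylcyclohexanone (racemic) | CC1CCCCC1=O | starting material
2 | lithium 6-methylcyclohex-1-en-1-olate | CC1CCCC=C1O[Li] | intermediate
3 | 2,6-dimethylcyclohexanone (cis/trans mixture) | CC1CCCC(C)C1=O | intermediate
4 | lithium 2,6-dimethylcyclohex-1-en-1-olate | CC1CCCC(C)=C1O[Li] | intermediate
5 | 2,2,6-trimethylcyclohexanone (racemic) | CC1CCCC(C)(C)C1=O | intermediate
6 | 2,6,6-trimethylcyclohex-1-en-1-yl trifluoromethanesulfonate | CC1=C(OS(=O)(=O)C(F)(F)F)C(C)(C)CCC1 | intermediate
7 | (4-bromobut-1-yn-1-yl)trimethylsilane | C[Si](C)(C)C#CCCBr | starting material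
8 | [4-(trimethylsilyl)but-3-yn-1-yl]zinc bromide | C[Si](C)(C)C#CCC[Zn]Br | intermediate
9 | trimethyl[4-(2,6,6-trimethylcyclohex-1-en-1-yl)but-1-yn-1-yl]silane | CC1=C(CCC#C[Si](C)(C)C)C(C)(C)CCC1 | intermediate
10 | 2-(but-3-yn-1-yl)-1,3,3-trimethylcyclohex-1-ene | CC1=C(CCC#C)C(C)(C)CCC1 | intermediate
11 | dimethyl[(1E)-2-methyl-4-(2,6,6-trimethylcyclohex-1-en-1-yl)but-1-en-1-yl]alumane | C[Al](C)/C=C(\C)CCC1=C(C)CCCC1(C)C | intermediate
12 | 2-[(3E)-4-iodo-3-methylbut-3-en-1-yl]-1,3,3-trimethylcyclohex-1-ene | CC1=C(CC/C(C)=C/I)C(C)(C)CCC1 | intermediate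
13 | 4-bromophenol | Oc1ccc(Br)cc1 | starting material
14 | 4-bromo-2-[(dimethylamino)methyl]phenol | CN(C)Cc1cc(Br)ccc1O | intermediate
15 | 2-methylbuta-1,3-diene (isoprene) | C=CC(C)=C | starting material
16 | 1-(5-bromo-2-hydroxyphenyl)-N,N,N-trimethylmethanaminium iodide | C[N+](C)(C)Cc1cc(Br)ccc1O.[I-] | intermediate
17 | (2-methylidenebut-3-en-1-yl)potassium | C=CC(=C)C[K] | intermediate
18 | (2-methylidenebut-3-en-1-yl)magnesium bromide | C=CC(=C)C[Mg]Br | intermediate
19 | 4-bromo-6-methylidenecyclohexa-2,4-dien-1-one | C=C1C=C(Br)C=CC1=O | intermediate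
20 | 4-bromo-2-(3-methylidenepent-4-en-1-yl)phenol | C=CC(=C)CCc1cc(Br)ccc1O | intermediate
21 | (2R)-6-bromo-2-ethenyl-2-methyl-3,4-dihydro-2H-chromene | C=C[C@@]1(C)CCc2cc(Br)ccc2O1 | intermediate
22 | (2R)-6-bromo-2-methyl-2-[(1E,3E)-4-methyl-6-(2,6,6-trimethylcyclohex-1-en-1-yl)hexa-1,3-dien-1-yl]-3,4-dihydro-2H-chromene | CC1=C(CC/C(C)=C/C=C/[C@@]2(C)CCc3cc(Br)ccc3O2)C(C)(C)CCC1 | intermediate
23 | [(2R)-2-methyl-2-[(1E,3E)-4-methyl-6-(2,6,6-trimethylcyclohex-1-en-1-yl)hexa-1,3-dien-1-yl]-3,4-dihydro-2H-chromen-6-yl]lithium | CC1=C(CC/C(C)=C/C=C/[C@@]2(C)CCc3cc([Li])ccc3O2)C(C)(C)CCC1 | intermediate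
24 | (2R)-2-methyl-2-[(1E,3E)-4-methyl-6-(2,6,6-trimethylcyclohex-1-en-1-yl)hexa-1,3-dien-1-yl]-3,4-dihydro-2H-chromene-6-carboxylic acid | CC1=C(CC/C(C)=C/C=C/[C@@]2(C)CCc3cc(C(=O)O)ccc3O2)C(C)(C)CCC1 | target

**Step count**
Total: 9 steps. Longest linear sequence: 6 steps (1, 2, 3, 4, 8, 9); the other branch (5, 6, 7, 8, 9) has 5.

**Steps most likely to fail, with fallbacks**

Step 7. Enantiocontrol at a fully substituted allylic carbon is unproven, and hydrogen-atom transfer to the wrong diene terminus would only isomerise the diene. The fallback sets out from 14. It is quaternised with MeI as in step 6 and treated with the dilithium derivative of 3-methylbut-2-en-1-ol (n-BuLi, TMEDA; then MgBr2·OEt2), which alkylates through its (Z)-methyl group, to give (Z)-4-bromo-2-(5-hydroxy-3-methylpent-3-en-1-yl)phenol F1. Selective acylation of the allylic hydroxyl (ClCO2Me, pyridine, CH2Cl2, −30 °C) gives (2Z)-5-(5-bromo-2-hydroxyphenyl)-3-methylpent-2-en-1-yl methyl carbonate F2. Closed-shell asymmetric allylic etherification (Pd2(dba)3·CHCl3, DACH-phenyl Trost ligand of the enantiomer that gives (R), AcOH, CH2Cl2, 23 °C), which has direct precedent for 2-methyl-2-vinylchromans, returns to the route at 21.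

Step 8. The alkylpalladium intermediate sits β to the ring oxygen, and zerovalent palladium could ionise the tertiary allylic aryl ether, opening the ring or eroding the ee. The fallback sets out from 21. Ozonolysis (O3, CH2Cl2/MeOH, −78 °C; PPh3) gives (2R)-6-bromo-2-methyl-3,4-dihydro-2H-chromene-2-carbaldehyde F3. Takai iodo-olefination (CHI3, CrCl2, THF, 0 °C) gives (2R)-6-bromo-2-[(E)-2-iodoethenyl]-2-methyl-3,4-dihydro-2H-chromene F4. Negishi coupling of F4 at 23 °C with alkenylalane 11 (made from 10 as in step 4 but not iodinated; Pd(PPh3)4, ZnCl2, THF) returns to the route at 22.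

Step 6. The metalated isoprene may polymerise or the quinone methide may oligomerise before it is trapped. The fallback sets out from 14. After the same quaternisation, the quinone methide is trapped with allenylmagnesium bromide (from propargyl bromide and Mg), which reacts through its propargylic terminus, to give 4-bromo-2-(but-3-yn-1-yl)phenol F5. Enyne cross-metathesis with ethylene (second-generation Grubbs catalyst, ethylene 1 atm, toluene, 60 °C) builds the 2-substituted butadiene and returns to the route at 20.

**Further compounds**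
F1 | step 7 | (Z)-4-bromo-2-(5-hydroxy-3-methylpent-3-en-1-yl)phenol | OC/C=C(/C)CCc1cc(Br)ccc1O
F2 | step 7 | (2Z)-5-(5-bromo-2-hydroxyphenyl)-3-methylpent-2-en-1-yl methyl carbonate | COC(=O)OC/C=C(/C)CCc1cc(Br)ccc1O
F3 | step 8 | (2R)-6-bromo-2-methyl-3,4-dihydro-2H-chromene-2-carbaldehyde | O=C[C@@]1(C)CCc2cc(Br)ccc2O1
F4 | step 8 | (2R)-6-bromo-2-[(E)-2-iodoethenyl]-2-methyl-3,4-dihydro-2H-chromene | I/C=C/[C@@]1(C)CCc2cc(Br)ccc2O1
F5 | step 6 | 4-bromo-2-(but-3-yn-1-yl)phenol | C#CCCc1cc(Br)ccc1O
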